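**Plan**

Ring numbering: C1 (quaternary; methyl and 4-methylpent-3-enyl), C2=C3, C4 (acyloxy), C5 (methyl carbinol), C6=C7, C8 (ketone), C9 (CH2OH)=C10, C11. The target is 1S,4R,5S with three cis ring alkenes.
Enabling feature: C4–C8, with oxygen on C4, C5 and C8 and the cis C6=C7 alkene, are the five carbons of furfural (CHO = C4, furan C2–C5 = C5–C8). A 2-furyl carbinol at C4 expands oxidatively to a 6-methoxy-2H-pyran-3(6H)-one with the C4 oxygen as ring oxygen, C5 as ketone and C8 as ketal carbon.
Retrosynthetic cuts, in order: the C4 ester and the silyl groups; ring bond C8–C9 (alkenyl–acyl); C5–CH3; the two C8–O bonds of the pyranone (back to the furan); C3–C4 (alkyne to furfural); C9=C10 (Wittig); C1–C2 (SN2′ on geranyl phosphate).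
Forward: geraniol gives the C1 enyne, then the C9–C11 iodoalkene arm, then the furyl carbinol. Anodic oxidation closes the six-membered pyranone. Methyl addition and oxidation give a lactone, whose carbonyl is attacked by the C9 alkenyllithium, closing the eleven-membered carbocycle as the pyran ring opens. Esterification and desilylation finish.
Stereochemistry: C1 from copper–carbene-catalysed SN2′ alkynylation; C4 from ProPhenol/Me2Zn alkynylation; C8 (temporary) from the anomeric effect; C5 from axial methyl addition anti to the C8 methoxy group; C2=C3 from Lindlar reduction; C9=C10 from the iodo-Wittig; C6=C7 from the furan.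

Key step: step 10

Remark: in the two ligand-controlled steps (2 and 9) the ligand antipode that leads to 1S and 4R is assumed to be chosen after the sense of induction is checked on the first run (Mosher esters for C4).

**Route**

Step 1
Reactants: 1 geraniol
Product: 2 geranyl diethyl phosphate
Conditions: ClP(O)(OEt)2, pyridine, CH2Cl2, 0 °C → rt
Reagents that add atoms: diethyl chlorophosphate, CCOP(=O)(Cl)OCC
Why: Phosphorylation of a primary allylic alcohol by a chlorophosphate with an amine base is a routine esterification that leaves the E alkene untouched and installs the leaving group for copper-catalysed allylic substitution.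

Step 2
Reactants: 2 geranyl diethyl phosphate; 3 trimethylsilylacetylene
Product: 6 [(3S)-3-ethenyl-3,7-dimethyloct-6-en-1-yn-1-yl]trimethylsilane, via lithium trimethylsilylacetylide 4 (not isolated), via diisobutyl(trimethylsilylethynyl)alane 5 (not isolated)
Conditions: 3, n-BuLi, THF, −78 °C; i-Bu2AlCl, −78 → 0 °C; then 2, CuCl2·2H2O (5 mol %), 4,5-diphenyl-1-(2-sulfonatophenyl)-3-(2,4,6-trimethylphenyl)imidazolinium zwitterion (one antipode, 5 mol %), THF, −15 °C
Reagents that add atoms: trimethylsilylacetylene (compound 3), C#C[Si](C)(C)C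
Why: Copper–N-heterocyclic carbene-catalysed enantioselective allylic substitution with a dialkyl(alkynyl)alane transfers only the alkynyl group and attacks the trisubstituted γ-carbon of the E phosphate (SN2′), so the quaternary centre C1 with its vinyl, methyl, homoprenyl and alkynyl groups is created under control of the chiral ligand.

Step 3
Reactants: 6 [(3S)-3-ethenyl-3,7-dimethyloct-6-en-1-yn-1-yl]trimethylsilane
Product: 8 (3S)-3,7-dimethyl-3-[(trimethylsilyl)ethynyl]oct-6-en-1-ol, via B-alkyl-9-borabicyclononane 7 (not isolated)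
Conditions: 9-BBN, THF, 0 °C → rt; then NaBO3·4H2O, H2O, rt
Reagents that add atoms: sodium perborate tetrahydrate (NaBO3·4H2O; gives the oxygen), [Na+].[Na+].O[B-]1(O)OO[B-](O)(O)OO1
Why: Anti-Markovnikov hydroboration–oxidation: the bulky dialkylborane should add to the monosubstituted alkene much faster than to the trisubstituted alkene or the silylated alkyne, and perborate oxidises the C–B bond without the hydroxide that could strip the alkynylsilane.

Step 4
Reactants: 8 (3S)-3,7-dimethyl-3-[(trimethylsilyl)ethynyl]oct-6-en-1-ol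
Product: 9 (3S)-3,7-dimethyl-3-[(trimethylsilyl)ethynyl]oct-6-enal
Conditions: Dess–Martin periodinane, CH2Cl2, 0 °C → rt
Reagents that add atoms: none
Why: Dess–Martin oxidation stops at the aldehyde, tolerates the alkene and the alkynylsilane, and the aldehyde has no α-stereocentre that could be lost.

Step 5
Reactants: 9 (3S)-3,7-dimethyl-3-[(trimethylsilyl)ethynyl]oct-6-enal
Product: 10 ethyl (2Z,5S)-2-iodo-5,9-dimethyl-5-[(trimethylsilyl)ethynyl]deca-2,8-dienoate
Conditions: Ph3P=CHCO2Et, N-iodosuccinimide, CH2Cl2, −20 °C; then 9, rt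
Reagents that add atoms: ethyl (triphenylphosphoranylidene)acetate, CCOC(=O)C=P(c1ccccc1)(c1ccccc1)c1ccccc1; N-iodosuccinimide, O=C1CCC(=O)N1I
Why: Iodo-Wittig olefination: the stabilised ylide is iodinated in the flask and then reacts with the aldehyde so that, as usual for stabilised ylides, the ester ends up trans to the alkyl chain and iodine therefore cis to C11 (2Z), the geometry that later makes C9=C10 a cis ring alkene.

Step 6
Reactants: 10 ethyl (2Z,5S)-2-iodo-5,9-dimethyl-5-[(trimethylsilyl)ethynyl]deca-2,8-dienoate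
Product: 11 (2Z,5S)-2-iodo-5,9-dimethyl-5-[(trimethylsilyl)ethynyl]deca-2,8-dien-1-ol
Conditions: i-Bu2AlH, CH2Cl2, −78 °C
Reagents that add atoms: none
Why: i-Bu2AlH reduces an α,β-unsaturated ester in 1,2-fashion to the allylic alcohol at low temperature without touching the C–I bond, the alkene geometry or the alkynylsilane.

Step 7
Reactants: 11 (2Z,5S)-2-iodo-5,9-dimethyl-5-[(trimethylsilyl)ethynyl]deca-2,8-dien-1-ol
Product: 12 tert-butyldiphenylsilyl ether of 11
Conditions: TBDPSCl, imidazole, CH2Cl2, rt
Reagents that add atoms: tert-butyl(chloro)diphenylsilane, CC(C)(C)[Si](Cl)(c1ccccc1)c1ccccc1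
Why: Imidazole-promoted silylation of a primary alcohol; the bulky tert-butyldiphenylsilyl ether is chosen because it should withstand the acid of steps 10 and 14 as well as the organolithium and organocerium reagents.

Step 8
Reactants: 12 tert-butyldiphenylsilyl ether of 11
Product: 13 tert-butyl{[(2Z,5S)-5-ethynyl-2-iodo-5,9-dimethyldeca-2,8-dien-1-yl]oxy}diphenylsilane
Conditions: K2CO3 (cat.), MeOH, rt
Reagents that add atoms: none
Why: Carbonate-catalysed methanolysis cleaves the C(sp)–Si bond selectively, since the hindered silyl ether and the alkenyl iodide are inert to these conditions, and frees the terminal alkyne for metalation.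

Step 9
Reactants: 13 tert-butyl{[(2Z,5S)-5-ethynyl-2-iodo-5,9-dimethyldeca-2,8-dien-1-yl]oxy}diphenylsilane; 14 furfural
Product: 16 (1R,4S,6Z)-8-[(tert-butyldiphenylsilyl)oxy]-1-(furan-2-yl)-7-iodo-4-methyl-4-(4-methylpent-3-en-1-yl)oct-6-en-2-yn-1-ol, via alkynyl(methyl)zinc 15 (not isolated)
Conditions: 13, Me2Zn, ProPhenol ligand [2,6-bis{[2-(hydroxydiphenylmethyl)pyrrolidin-1-yl]methyl}-4-methylphenol, one antipode, 10 mol %], Ph3P=O (20 mol %), toluene, 0 °C; then 14, 4 °C
Reagents that add atoms: furfural (compound 14), O=Cc1ccco1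
Why: Zinc–ProPhenol-catalysed asymmetric alkynylation: the dinuclear zinc complex holds furfural and the alkynylzinc 15 together and delivers the alkynyl group to one face of the aldehyde, so that C4 is set as R by the ligand, independently of the distant C1 centre.

Step 10
Reactants: 16 (1R,4S,6Z)-8-[(tert-butyldiphenylsilyl)oxy]-1-(furan-2-yl)-7-iodo-4-methyl-4-(4-methylpent-3-en-1-yl)oct-6-en-2-yn-1-ol; 17 methanol
Product: 19 (2R,6S)-2-[(3S,5Z)-7-[(tert-butyldiphenylsilyl)oxy]-6-iodo-3-methyl-3-(4-methylpent-3-en-1-yl)hept-5-en-1-yn-1-yl]-6-methoxy-2H-pyran-3(6H)-one (trans), via 2,5-dimethoxy-2,5-dihydrofuran 18 (not isolated)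
Conditions: undivided cell, graphite anode, Pt cathode, Et4NOTs, 2,6-lutidine, MeOH, −20 °C, anode held just above the furan wave (expected near +1.4 V vs Ag/AgCl), 2.1 F/mol; then CF3CO2H, 0 °C → rt
Reagents that add atoms: methanol (compound 17), CO
Why: Two-electron oxidation at the anode converts the furan, the π system of lowest oxidation potential in 16, into a cation that methanol captures at C5 and C8 to give the 2,5-dimethoxy-2,5-dihydrofuran 18; acid then ionises the C8 acetal, the C4 hydroxyl adds to the C8 oxocarbenium ion and the C5 hemiketal loses methanol to unveil the ketone, so that the C8–O(C4) and C8–OMe bonds are the ones formed. The closest known reaction type is the electrochemical Achmatowicz reaction, that is anodic methoxylation of a 2-furylcarbinol followed by acid rearrangement to a 6-alkoxy-2H-pyran-3(6H)-one. The six-membered ring closes in a 6-exo-trig mode, the oxygen attacking the trigonal C8 whose C=O bond lies outside the new ring. The new stereocentre C8 is under thermodynamic control: acid in methanol equilibrates the ketal, and the anomeric effect favours the axial methoxy group trans to the equatorial C4 substituent, while C4 itself is not touched. The step needs the furan to be oxidised ahead of the trisubstituted alkene, the alkyne, the alkenyl iodide and the arylsilane; holding the anode at the furan wave and stopping near two faradays per mole should secure this, and the lutidine buffer protects the silyl ether until acid is added on purpose.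

Step 11
Reactants: 19 trans-pyranone from step 10
Product: 20 (2R,3S,6S)-2-[(3S,5Z)-7-[(tert-butyldiphenylsilyl)oxy]-6-iodo-3-methyl-3-(4-methylpent-3-en-1-yl)hept-5-en-1-yn-1-yl]-6-methoxy-3-methyl-3,6-dihydro-2H-pyran-3-ol
Conditions: CeCl3, MeLi, THF, −78 °C; then 19, −78 °C; H2O
Reagents that add atoms: methyllithium, [Li]C
Why: Organocerium (Imamoto) 1,2-addition: methylcerium dichloride is nucleophilic but hardly basic, so it should add to the C5 ketone without enolising the acidic C4–H or adding in 1,4-fashion, and it should approach axially on the face opposite the axial C8 methoxy group, as hydride does in Luche reductions of such pyranones, which places the methyl group cis to the C4 chain and sets C5 as S.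

Step 12
Reactants: 20 tertiary alcohol from step 11
Product: 21 triethylsilyl ether of 20 at the C5 hydroxyl
Conditions: Et3SiOTf, 2,6-lutidine, CH2Cl2, −78 °C
Reagents that add atoms: triethylsilyl trifluoromethanesulfonate, CC[Si](CC)(CC)OS(=O)(=O)C(F)(F)F
Why: Silyl triflate–lutidine silylation is the standard way to protect a tertiary alcohol; the ether keeps the C5 oxygen from competing with the C4 oxygen for C8 once the ketal is opened, and low temperature with excess base should leave the allylic ketal untouched.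

Step 13
Reactants: 21 triethylsilyl ether of 20
Product: 22 (2R,3S,6S)-2-[(1Z,3S,5Z)-7-[(tert-butyldiphenylsilyl)oxy]-6-iodo-3-methyl-3-(4-methylpent-3-en-1-yl)hepta-1,5-dien-1-yl]-6-methoxy-3-methyl-3-[(triethylsilyl)oxy]-3,6-dihydro-2H-pyran
Conditions: H2 (1 atm), Pd/CaCO3 poisoned with Pb(OAc)2 (Lindlar catalyst), quinoline, EtOAc, rt
Reagents that add atoms: none
Why: Lindlar semi-hydrogenation adds hydrogen syn to the alkyne and so gives the cis C2=C3 alkene, while the lead- and quinoline-poisoned catalyst should spare the C–I bond, the ring alkene and the trisubstituted alkenes.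

Step 14
Reactants: 22 cis-dienyl methyl ketal from step 13
Product: 23 (5S,6R)-6-[(1Z,3S,5Z)-7-[(tert-butyldiphenylsilyl)oxy]-6-iodo-3-methyl-3-(4-methylpent-3-en-1-yl)hepta-1,5-dien-1-yl]-5-methyl-5-[(triethylsilyl)oxy]-5,6-dihydro-2H-pyran-2-ol (anomer mixture)
Conditions: PPTS (cat.), acetone–H2O, rt
Reagents that add atoms: water, O
Why: Hydrolysis of an allylic methyl ketal proceeds through an allyl-stabilised oxocarbenium ion and so needs only a weak acid that both silyl ethers should tolerate; the anomer mixture at C8 is of no consequence because C8 is oxidised next.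

Step 15
Reactants: 23 lactol from step 14
Product: 24 (5S,6R)-6-[(1Z,3S,5Z)-7-[(tert-butyldiphenylsilyl)oxy]-6-iodo-3-methyl-3-(4-methylpent-3-en-1-yl)hepta-1,5-dien-1-yl]-5-methyl-5-[(triethylsilyl)oxy]-5,6-dihydro-2H-pyran-2-one
Conditions: PhI(OAc)2, TEMPO (cat.), CH2Cl2, rt
Reagents that add atoms: none
Why: TEMPO-catalysed oxidation with PhI(OAc)2 converts a lactol into the lactone under nearly neutral conditions that leave the alkenes, the C–I bond and the silyl ethers alone, and it removes the temporary C8 stereocentre.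

Step 16
Reactants: 24 unsaturated δ-lactone from step 15
Product: 26 eleven-membered hydroxy dienone (1S,4R,5S; free C4 hydroxyl; C5 triethylsilyl ether; C8 ketone; C9 CH2O-tert-butyldiphenylsilyl; ring alkenes all cis), via alkenyllithium 25 (not isolated)
Conditions: t-BuLi (2.1 equiv), THF (0.003 M), −78 °C; then AcOH, −78 °C
Reagents that add atoms: none
Why: Proposed new method: iodine–lithium exchange with t-BuLi at −78 °C is faster than addition to the lactone, the resulting alkenyllithium 25 holds the metal cis to C11 and attacks the lactone carbonyl C8 in 1,2-fashion through a nine-membered ring that contains the lactone oxygen, and the bridged lithium hemiketalate then opens to the eleven-membered dienone and the C4 alkoxide, so that the medium ring arises by ring expansion and not by end-to-end closure; the closest known reaction types are the Parham anionic cyclisation of halo esters and the samarium diiodide-promoted intramolecular acyl substitution of iodoalkyl lactones to ring-expanded hydroxy ketones, neither of which has been shown for an alkenyllithium closing an eleven-membered ring.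

Step 17
Reactants: 26 eleven-membered hydroxy dienone; 27 3-methylbut-2-enoyl chloride
Product: 28 C4 3-methylbut-2-enoate of 26
Conditions: 27, pyridine, DMAP (cat.), CH2Cl2, 0 °C
Reagents that add atoms: 3-methylbut-2-enoyl chloride (compound 27), CC(C)=CC(=O)Cl
Why: DMAP-catalysed acylation with an acid chloride: the secondary allylic C4 hydroxyl of the open hydroxy ketone is the only unhindered hydroxyl (C5 is silylated, and any transannular hemiketal form is in equilibrium with the open form and has only a tertiary hydroxyl), and pyridine in place of a trialkylamine limits vinylketene formation and deconjugation of the acyl group.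

Step 18
Reactants: 28 C4 3-methylbut-2-enoate of 26
Product: 29 target CNP0230506.4
Conditions: HF·pyridine, pyridine, THF, 0 °C → rt
Reagents that add atoms: none
Why: Fluoride cleaves both Si–O bonds because of the strength of the Si–F bond, and the pyridine-buffered reagent should spare the ester, the tertiary allylic alcohol and the cross-conjugated dienone.

**Compound list**

1 | geraniol | CC(C)=CCC/C(C)=C/CO | starting material
2 | geranyl diethyl phosphate | CCOP(=O)(OCC)OC/C=C(\C)CCC=C(C)C | intermediate
3 | trimethylsilylacetylene | C#C[Si](C)(C)C | starting material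
4 | lithium trimethylsilylacetylide (not isolated) | [Li]C#C[Si](C)(C)C | intermediate
5 | diisobutyl(trimethylsilylethynyl)alane (not isolated) | CC(C)C[Al](CC(C)C)C#C[Si](C)(C)C | intermediate
6 | [(3S)-3-ethenyl-3,7-dimethyloct-6-en-1-yn-1-yl]trimethylsilane | CC(C)=CCC[C@](C)(C#C[Si](C)(C)C)C=C | intermediate
7 | B-alkyl-9-borabicyclo[3.3.1]nonane from 6, boron on the former terminal vinyl carbon (not isolated) | CC(C)=CCC[C@](C)(C#C[Si](C)(C)C)CCB1C2CCCC1CCC2 | intermediate
8 | (3S)-3,7-dimethyl-3-[(trimethylsilyl)ethynyl]oct-6-en-1-ol | CC(C)=CCC[C@](C)(C#C[Si](C)(C)C)CCO | intermediate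
9 | (3S)-3,7-dimethyl-3-[(trimethylsilyl)ethynyl]oct-6-enal | CC(C)=CCC[C@](C)(C#C[Si](C)(C)C)CC=O | intermediate
10 | ethyl (2Z,5S)-2-iodo-5,9-dimethyl-5-[(trimethylsilyl)ethynyl]deca-2,8-dienoate | CC(C)=CCC[C@](C)(C#C[Si](C)(C)C)C/C=C(\I)C(=O)OCC | intermediate
11 | (2Z,5S)-2-iodo-5,9-dimethyl-5-[(trimethylsilyl)ethynyl]deca-2,8-dien-1-ol | CC(C)=CCC[C@](C)(C#C[Si](C)(C)C)C/C=C(\I)CO | intermediate
12 | tert-butyldiphenylsilyl ether of 11 | CC(C)=CCC[C@](C)(C#C[Si](C)(C)C)C/C=C(\I)CO[Si](c1ccccc1)(c1ccccc1)C(C)(C)C | intermediate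
13 | tert-butyl{[(2Z,5S)-5-ethynyl-2-iodo-5,9-dimethyldeca-2,8-dien-1-yl]oxy}diphenylsilane | CC(C)=CCC[C@](C)(C#C)C/C=C(\I)CO[Si](c1ccccc1)(c1ccccc1)C(C)(C)C | intermediate
14 | furfural | O=Cc1ccco1 | starting material
15 | alkynyl(methyl)zinc from 13 (not isolated) | CC(C)=CCC[C@](C)(C#C[Zn]C)C/C=C(\I)CO[Si](c1ccccc1)(c1ccccc1)C(C)(C)C | intermediate
16 | (1R,4S,6Z)-8-[(tert-butyldiphenylsilyl)oxy]-1-(furan-2-yl)-7-iodo-4-methyl-4-(4-methylpent-3-en-1-yl)oct-6-en-2-yn-1-ol | CC(C)=CCC[C@](C)(C#C[C@@H](O)c1ccco1)C/C=C(\I)CO[Si](c1ccccc1)(c1ccccc1)C(C)(C)C | intermediate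
17 | methanol | CO | starting material
18 | 2,5-dimethoxy-2,5-dihydrofuran carbinol from 16, mixture at the two acetal carbons (not isolated) | CC(C)=CCC[C@](C)(C#C[C@@H](O)C1(OC)C=CC(OC)O1)C/C=C(\I)CO[Si](c1ccccc1)(c1ccccc1)C(C)(C)C | intermediate
19 | (2R,6S)-2-[(3S,5Z)-7-[(tert-butyldiphenylsilyl)oxy]-6-iodo-3-methyl-3-(4-methylpent-3-en-1-yl)hept-5-en-1-yn-1-yl]-6-methoxy-2H-pyran-3(6H)-one (trans) | CC(C)=CCC[C@](C)(C#C[C@H]1O[C@H](OC)C=CC1=O)C/C=C(\I)CO[Si](c1ccccc1)(c1ccccc1)C(C)(C)C | intermediate
20 | (2R,3S,6S)-2-alkynyl-6-methoxy-3-methyl-3,6-dihydro-2H-pyran-3-ol, alkynyl group as in 19 | CC(C)=CCC[C@](C)(C#C[C@H]1O[C@H](OC)C=C[C@]1(C)O)C/C=C(\I)CO[Si](c1ccccc1)(c1ccccc1)C(C)(C)C | intermediate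
21 | triethylsilyl ether of 20 at the C5 hydroxyl | CC(C)=CCC[C@](C)(C#C[C@H]1O[C@H](OC)C=C[C@]1(C)O[Si](CC)(CC)CC)C/C=C(\I)CO[Si](c1ccccc1)(c1ccccc1)C(C)(C)C | intermediate
22 | (2R,3S,6S)-2-[(1Z,3S,5Z)-7-[(tert-butyldiphenylsilyl)oxy]-6-iodo-3-methyl-3-(4-methylpent-3-en-1-yl)hepta-1,5-dien-1-yl]-6-methoxy-3-methyl-3-[(triethylsilyl)oxy]-3,6-dihydro-2H-pyran | CC(C)=CCC[C@](C)(/C=C\[C@H]1O[C@H](OC)C=C[C@]1(C)O[Si](CC)(CC)CC)C/C=C(\I)CO[Si](c1ccccc1)(c1ccccc1)C(C)(C)C | intermediate
23 | (5S,6R)-6-dienyl-5-methyl-5-[(triethylsilyl)oxy]-5,6-dihydro-2H-pyran-2-ol, dienyl group as in 22, anomer mixture | CC(C)=CCC[C@](C)(/C=C\[C@H]1OC(O)C=C[C@]1(C)O[Si](CC)(CC)CC)C/C=C(\I)CO[Si](c1ccccc1)(c1ccccc1)C(C)(C)C | intermediate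
24 | (5S,6R)-6-dienyl-5-methyl-5-[(triethylsilyl)oxy]-5,6-dihydro-2H-pyran-2-one, dienyl group as in 22 | CC(C)=CCC[C@](C)(/C=C\[C@H]1OC(=O)C=C[C@]1(C)O[Si](CC)(CC)CC)C/C=C(\I)CO[Si](c1ccccc1)(c1ccccc1)C(C)(C)C | intermediate
25 | alkenyllithium from 24, lithium in place of iodine at C9 (not isolated) | CC(C)=CCC[C@](C)(/C=C\[C@H]1OC(=O)C=C[C@]1(C)O[Si](CC)(CC)CC)C/C=C(\[Li])CO[Si](c1ccccc1)(c1ccccc1)C(C)(C)C | intermediate
26 | eleven-membered hydroxy dienone: 1S,4R,5S; C4 hydroxyl free; C5 triethylsilyl ether; C8 ketone; C9 CH2O-tert-butyldiphenylsilyl; ring alkenes C2=C3, C6=C7, C9=C10 all cis | CC(C)=CCC[C@]1(C)/C=C\[C@@H](O)[C@@](C)(O[Si](CC)(CC)CC)/C=C\C(=O)/C(CO[Si](c2ccccc2)(c2ccccc2)C(C)(C)C)=C\C1 | intermediate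
27 | 3-methylbut-2-enoyl chloride | CC(C)=CC(=O)Cl | starting material
28 | C4 3-methylbut-2-enoate of 26 | CC(C)=CCC[C@]1(C)/C=C\[C@@H](OC(=O)C=C(C)C)[C@@](C)(O[Si](CC)(CC)CC)/C=C\C(=O)/C(CO[Si](c2ccccc2)(c2ccccc2)C(C)(C)C)=C\C1 | intermediate
29 | CNP0230506.4: 1S,4R,5S eleven-membered dienone with C4 3-methylbut-2-enoate, C5 methyl carbinol, C9 hydroxymethyl, three cis ring alkenes | CC(C)=CCC[C@]1(C)/C=C\[C@@H](OC(=O)C=C(C)C)[C@@](C)(O)/C=C\C(=O)/C(CO)=C\C1 | target

**Step count and risks**

Total step count: 18. Longest linear sequence: 18 steps, from geraniol 1 to 29; compounds 3, 14, 17 and 27 enter as purchased materials.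

Steps most likely to fail:

1. Step 16. Protonation or β-elimination of the alkenyllithium, conjugate or intermolecular attack, or direct addition of t-BuLi to the lactone may outrun the transannular acyl substitution. The fallback uses known chemistry only, sets out from lactol 23 and comes back at 28. Luche reduction (NaBH4, CeCl3·7H2O, MeOH, 0 °C) of the open hydroxy enal form gives the (Z)-allylic C4,C8-diol F1. Selective silylation of the primary hydroxyl (Et3SiCl, imidazole, CH2Cl2, −40 °C) gives the C8 triethylsilyl ether F2. Acylation of the C4 hydroxyl with 27 (pyridine, DMAP) gives the C4 3-methylbut-2-enoate F3. PPTS in MeOH at 0 °C removes only the primary triethylsilyl group to give the C8 alcohol F4. Dess–Martin oxidation gives the (Z)-enal F5. Nozaki–Hiyama–Kishi cyclisation (CrCl2, NiCl2 cat., DMSO–THF, high dilution) joins C8 and C9 to give the macrocyclic C8 carbinol F6 as an epimer mixture. Dess–Martin oxidation then gives 28.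

2. Step 10. Competing oxidation of the electron-rich trisubstituted alkene, loss of the silyl ether or epimerisation at C4 during the acid stage, or weak anomer control may erode the step. The fallback sets out from 16 and comes back at 19. Hydroxyl-directed oxidation of the furan with VO(acac)2 (cat.) and t-BuOOH in CH2Cl2 at 0 °C (the chemical Achmatowicz rearrangement) gives the 6-hydroxypyranone F7. HC(OMe)3, MeOH and PPTS then convert it into the methyl ketal 19 under the same anomeric control.

3. Step 13. Hydrogenolysis of the C–I bond or over-reduction may compete with slow hydrogenation of the hindered alkyne next to C1. The fallback sets out from 21 and comes back at 22. Syn-hydroboration of the alkyne with dicyclohexylborane (THF, 0 °C) gives the alkenyl(dicyclohexyl)borane F8 (boron at C3; the C2 regioisomer would behave alike). Protonolysis of its C–B bond with AcOH, which proceeds with retention, gives the cis alkene 22 without hydrogen or palladium.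

Further compounds
F1 | step 16 | (Z)-allylic C4,C8-diol from 23 (C5 triethylsilyl ether retained) | CC(C)=CCC[C@](C)(/C=C\[C@@H](O)[C@@](C)(O[Si](CC)(CC)CC)/C=C\CO)C/C=C(\I)CO[Si](c1ccccc1)(c1ccccc1)C(C)(C)C
F2 | step 16 | C8 triethylsilyl ether of F1 | CC(C)=CCC[C@](C)(/C=C\[C@@H](O)[C@@](C)(O[Si](CC)(CC)CC)/C=C\CO[Si](CC)(CC)CC)C/C=C(\I)CO[Si](c1ccccc1)(c1ccccc1)C(C)(C)C
F3 | step 16 | C4 3-methylbut-2-enoate of F2 | CC(C)=CCC[C@](C)(/C=C\[C@@H](OC(=O)C=C(C)C)[C@@](C)(O[Si](CC)(CC)CC)/C=C\CO[Si](CC)(CC)CC)C/C=C(\I)CO[Si](c1ccccc1)(c1ccccc1)C(C)(C)C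
F4 | step 16 | C8 alcohol from F3 | CC(C)=CCC[C@](C)(/C=C\[C@@H](OC(=O)C=C(C)C)[C@@](C)(O[Si](CC)(CC)CC)/C=C\CO)C/C=C(\I)CO[Si](c1ccccc1)(c1ccccc1)C(C)(C)C
F5 | step 16 | (Z)-enal from F4 | CC(C)=CCC[C@](C)(/C=C\[C@@H](OC(=O)C=C(C)C)[C@@](C)(O[Si](CC)(CC)CC)/C=C\C=O)C/C=C(\I)CO[Si](c1ccccc1)(c1ccccc1)C(C)(C)C
F6 | step 16 | macrocyclic C8 carbinol (epimer mixture at C8) | CC(C)=CCC[C@]1(C)/C=C\[C@@H](OC(=O)C=C(C)C)[C@@](C)(O[Si](CC)(CC)CC)/C=C\C(O)/C(CO[Si](c2ccccc2)(c2ccccc2)C(C)(C)C)=C\C1
F7 | step 10 | 6-hydroxy-2H-pyran-3(6H)-one from 16 (anomer mixture) | CC(C)=CCC[C@](C)(C#C[C@H]1OC(O)C=CC1=O)C/C=C(\I)CO[Si](c1ccccc1)(c1ccccc1)C(C)(C)C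
F8 | step 13 | alkenyl(dicyclohexyl)borane from 21, boron at C3 | CC(C)=CCC[C@](C)(/C=C(\[C@H]1O[C@H](OC)C=C[C@]1(C)O[Si](CC)(CC)CC)B(C1CCCCC1)C1CCCCC1)C/C=C(\I)CO[Si](c1ccccc1)(c1ccccc1)C(C)(C)C
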